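Retrosynthesis: once three benzyl groups are removed, ring C is cut at O1–C2, ring A at C4a–C8a, the chain at C4–C4a (acylation of a triacetate trianion) and at C2=C3 (aldol condensation), and the dioxane ring (ring D) at its two alkyl C–O bonds.
Enabling feature: ring A (C4a, C5, C6, C7, C8, C8a) is a phloroglucinol that carries the C4 carbonyl on C4a, the oxygen pattern of a folded acetate chain in which C4a is a methylene between two ketones and C8a an ester carbon.
Forward: ring D is built first on 3,4-dihydroxybenzaldehyde; the aldehyde is extended to a (Z)-α-benzyloxycinnamoyl Weinreb amide, which acylates the trianion of methyl 3,5-dioxohexanoate to give a linear 3,5,7-trioxo ester.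
Mg(OMe)2 then folds this chain into ring A by Claisen condensation, I2 in DMSO closes ring C, and hydrogenolysis frees the three benzylated hydroxyl groups.
Stereochemistry: both centres come from one Sharpless epoxidation with L-(+)-tartrate; the benzylic carbon is inverted by SN2 opening with the 4-O phenoxide and its neighbour by Mitsunobu closure, which leaves the trans-(2R,3R) dioxane.

Key step: step 11

Remark: the triketo ester and the polyphenolic ketones are drawn in their keto forms although they should exist largely as enol or chelated tautomers; alkoxides, phenoxides and magnesium chelates are treated as forms of their parent compounds, and only the two preformed carbon nucleophiles are numbered.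
Abbreviation in names: Bdx = (2R,3R)-2-[4-(benzyloxy)-3-methoxyphenyl]-3-[(benzyloxy)methyl]-2,3-dihydro-1,4-benzodioxin-6-yl.

Step 1
Reactants: 1 4-(benzyloxy)-3-methoxybenzaldehyde (O-benzylvanillin, purchased)
Product: 2 ethyl (2E)-3-[4-(benzyloxy)-3-methoxyphenyl]prop-2-enoate
Conditions: (EtO)2P(O)CH2CO2Et, NaH, THF, 0 °C to rt
Reagents that add atoms: triethyl phosphonoacetate CCOC(=O)CP(=O)(OCC)OCC
Why: Horner–Wadsworth–Emmons olefination of an aromatic aldehyde with a stabilised phosphonate anion should give the (E)-cinnamate under thermodynamic control.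

Step 2
Reactants: 2 ethyl (2E)-3-[4-(benzyloxy)-3-methoxyphenyl]prop-2-enoate
Product: 3 (2E)-3-[4-(benzyloxy)-3-methoxyphenyl]prop-2-en-1-ol
Conditions: i-Bu2AlH (2.2 equiv), CH2Cl2, −78 to 0 °C; aq. KNaC4H4O6 work-up
Reagents that add atoms: none
Why: 1,2-reduction of a conjugated ester by i-Bu2AlH at low temperature should stop at the allylic alcohol and leave the alkene and the benzyl ether untouched.

Step 3
Reactants: 3 (2E)-3-[4-(benzyloxy)-3-methoxyphenyl]prop-2-en-1-ol
Product: 4 [(2S,3S)-3-[4-(benzyloxy)-3-methoxyphenyl]oxiran-2-yl]methanol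
Conditions: Ti(OiPr)4 (10 mol%), L-(+)-diisopropyl tartrate (13 mol%), t-BuOOH (decane), 4 Å MS, CH2Cl2, −25 °C; aq. NaOH–NaCl work-up
Reagents that add atoms: tert-butyl hydroperoxide CC(C)(C)OO
Why: Sharpless asymmetric epoxidation, in which the titanium–L-(+)-tartrate complex binds the allylic hydroxyl and delivers oxygen to the alkene face that gives the (2S,3S)-epoxy alcohol, so both stereocentres of the later dioxane ring are set by the reagent in one step, while catalytic loading, low temperature and a basic work-up protect the electron-rich aryl epoxide.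

Step 4
Reactants: 4 [(2S,3S)-3-[4-(benzyloxy)-3-methoxyphenyl]oxiran-2-yl]methanol
Product: 5 (2S,3S)-2-[(benzyloxy)methyl]-3-[4-(benzyloxy)-3-methoxyphenyl]oxirane
Conditions: NaH, BnBr, n-Bu4NI (cat.), THF, 0 °C to rt
Reagents that add atoms: benzyl bromide BrCc1ccccc1
Why: Williamson etherification of the primary alkoxide in an aprotic medium at 0 °C should outrun Payne rearrangement and masks the hydroxyl that would otherwise compete in step 6.

Step 5
Reactants: 5 (2S,3S)-2-[(benzyloxy)methyl]-3-[4-(benzyloxy)-3-methoxyphenyl]oxirane; 6 3,4-dihydroxybenzaldehyde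
Product: 7 4-{[(1R,2S)-3-(benzyloxy)-1-[4-(benzyloxy)-3-methoxyphenyl]-2-hydroxypropyl]oxy}-3-hydroxybenzaldehyde
Conditions: 6 (1.5 equiv), Cs2CO3 (0.3 equiv), DMF, 80 °C
Reagents that add atoms: none
Why: Base-catalysed phenol–epoxide opening, in which substoichiometric carbonate ionises only the more acidic hydroxyl of 6 (para to the formyl group) and this phenoxide attacks the aryl-activated benzylic carbon rather than the carbon deactivated by the adjacent benzyloxymethyl group, by SN2 with inversion (3S becomes 1R) and without a Lewis acid that could ionise the benzylic C–O bond.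

Step 6
Reactants: 7 4-{[(1R,2S)-3-(benzyloxy)-1-[4-(benzyloxy)-3-methoxyphenyl]-2-hydroxypropyl]oxy}-3-hydroxybenzaldehyde
Product: 8 (2R,3R)-2-[4-(benzyloxy)-3-methoxyphenyl]-3-[(benzyloxy)methyl]-2,3-dihydro-1,4-benzodioxine-6-carbaldehyde (Bdx–CHO)
Conditions: PPh3, DIAD, THF, 0 °C to rt
Reagents that add atoms: none
Why: Intramolecular Mitsunobu etherification, in which the secondary alcohol is activated as its oxyphosphonium ion and displaced by the neighbouring phenol in a 6-exo-tet closure with inversion (2S becomes 3R), so that two inversions on the trans-epoxide give the trans-(2R,3R) dioxane.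

Step 7
Reactants: 8 Bdx–CHO; 9 methyl 2-(benzyloxy)acetate
Product: 11 methyl 2-(benzyloxy)-3-hydroxy-3-Bdx-propanoate (mixture of diastereomers), via lithium enolate of methyl benzyloxyacetate 10 (not isolated)
Conditions: 9, LiN(i-Pr)2, THF, −78 °C; then 8, −78 °C; AcOH quench
Reagents that add atoms: none
Why: Aldol addition of a lithium ester enolate to a non-enolisable aromatic aldehyde at −78 °C, in which the two new centres need no control because both are removed in step 8.

Step 8
Reactants: 11 methyl 2-(benzyloxy)-3-hydroxy-3-Bdx-propanoate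
Product: 13 methyl (2Z)-2-(benzyloxy)-3-Bdx-prop-2-enoate, via methanesulfonate of the aldol adduct 12 (not isolated)
Conditions: MsCl, Et3N, CH2Cl2, 0 °C; then DBU, rt
Reagents that add atoms: none
Why: Mesylation followed by E1cB elimination should give the conjugated α-alkoxycinnamate mainly as the (Z)-isomer (aryl trans to the ester), the preferred geometry of the equilibrating ester enolate; any (E)-isomer would converge later because the alkene geometry is lost when ring C forms.

Step 9
Reactants: 13 methyl (2Z)-2-(benzyloxy)-3-Bdx-prop-2-enoate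
Product: 14 (2Z)-2-(benzyloxy)-3-Bdx-N-methoxy-N-methylprop-2-enamide
Conditions: MeNH(OMe)·HCl, i-PrMgCl, THF, −20 to 0 °C
Reagents that add atoms: N,O-dimethylhydroxylamine hydrochloride CNOC.Cl
Why: Weinreb amide formation by aminolysis of the ester with the chloromagnesium amide is standard for conjugated esters, and the weakly electrophilic α-alkoxy enoate should not undergo conjugate addition.

Step 10
Reactants: 14 (2Z)-2-(benzyloxy)-3-Bdx-N-methoxy-N-methylprop-2-enamide; 15 methyl 3,5-dioxohexanoate
Product: 17 methyl (8Z)-8-(benzyloxy)-9-Bdx-3,5,7-trioxonon-8-enoate, via trilithium trianion of methyl 3,5-dioxohexanoate 16 (not isolated)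
Conditions: 15 (2 equiv), LiN(i-Pr)2 (6.1 equiv), THF, 0 °C; then 14, −78 to −20 °C; cold 1 M HCl
Reagents that add atoms: none
Why: Acylation of a polyketide trianion, in which the last-formed and most basic terminal carbanion of 16 adds to the Weinreb amide carbonyl to give a chelated tetrahedral adduct that survives until work-up, which prevents over-addition and proton transfer to the product and favours 1,2- over 1,4-addition.

Step 11
Reactants: 17 methyl (8Z)-8-(benzyloxy)-9-Bdx-3,5,7-trioxonon-8-enoate
Product: 18 (2Z)-2-(benzyloxy)-3-Bdx-1-(2,4,6-trihydroxyphenyl)prop-2-en-1-one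
Conditions: Mg(OMe)2 (8 equiv), MeOH, 25 to 45 °C; cold 1 M HCl work-up
Reagents that add atoms: none
Why: Mg(OMe)2 deprotonates the active methylene groups and divalent magnesium holds the polyenolate folded by chelating neighbouring carbonyl oxygens, so that the chain C6 methylene (future C4a, between the C5 and C7 carbonyls) adds to the ester carbonyl C1 (future C8a); methoxide then leaves and the 2-acylcyclohexane-1,3,5-trione enolises to the aromatic triol, which makes the sequence irreversible. The closest known reaction type is the magnesium-methoxide-mediated intramolecular Claisen condensation of 7-aryl- and 7-styryl-3,5,7-trioxoheptanoates to acylphloroglucinols, the laboratory counterpart of chalcone synthase folding. Ring A closes in the 6-exo-trig mode, the attacked ester C=O lying outside the forming ring. No stereocentre is created, and the two dioxane stereocentres are not enolisable and should pass unchanged. The step needs Claisen closure to win over aldol closure of the C2 methylene onto the C7 ketone (which would give a resorcylate) and over pyranone formation: the C7 carbonyl is the least electrophilic ketone because it is conjugated to the electron-rich α-benzyloxystyrene unit and shielded by the benzyloxy group, the chelating counter-ion in methanol favours C-acylation at the ester, and a 4-hydroxy-2-pyranone formed by O-acylation would be reopened by methoxide and returned to the productive path. The α-benzyloxy enone should also resist conjugate addition of methoxide, and ring A emerges as free phenols, so it needs no protecting groups.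

Step 12
Reactants: 18 (2Z)-2-(benzyloxy)-3-Bdx-1-(2,4,6-trihydroxyphenyl)prop-2-en-1-one
Product: 20 3-(benzyloxy)-2-Bdx-5,7-dihydroxy-4H-chromen-4-one, via 3-benzyloxyflavanone 19 (not isolated)
Conditions: I2 (10 mol%), DMSO, 120 °C
Reagents that add atoms: none
Why: Oxidative cyclisation of a 2'-hydroxychalcone with catalytic I2 in DMSO, in which one of the two equivalent ortho-hydroxyl groups adds to the enone β-carbon (6-endo-trig oxa-Michael addition) to give flavanone 19, which is iodinated at C3 through its enol and loses HI across C2–C3 while DMSO reoxidises iodide to I2; the α-benzyloxy group blocks the aurone pathway, and any 19 already formed in step 11 converges here.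

Step 13
Reactants: 20 3-(benzyloxy)-2-Bdx-5,7-dihydroxy-4H-chromen-4-one
Product: 21 3,5,7-trihydroxy-2-[(2R,3R)-2-(4-hydroxy-3-methoxyphenyl)-3-(hydroxymethyl)-2,3-dihydro-1,4-benzodioxin-6-yl]-4H-chromen-4-one (target)
Conditions: H2 (1 atm), Pd/C, THF–MeOH, rt
Reagents that add atoms: none
Why: Hydrogenolysis over Pd/C should cleave the aryl, enol and alkyl benzyl ethers, while the flavonol C2=C3 bond and the hindered cyclic benzylic C–O bond of the dioxane ring should remain.

Compound list
1 | 4-(benzyloxy)-3-methoxybenzaldehyde | COc1cc(C=O)ccc1OCc1ccccc1 | starting material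
2 | ethyl (2E)-3-[4-(benzyloxy)-3-methoxyphenyl]prop-2-enoate | CCOC(=O)/C=C/c1ccc(OCc2ccccc2)c(OC)c1 | intermediate
3 | (2E)-3-[4-(benzyloxy)-3-methoxyphenyl]prop-2-en-1-ol | OC/C=C/c1ccc(OCc2ccccc2)c(OC)c1 | intermediate
4 | [(2S,3S)-3-[4-(benzyloxy)-3-methoxyphenyl]oxiran-2-yl]methanol | COc1cc([C@@H]2O[C@H]2CO)ccc1OCc1ccccc1 | intermediate
5 | (2S,3S)-2-[(benzyloxy)methyl]-3-[4-(benzyloxy)-3-methoxyphenyl]oxirane | COc1cc([C@@H]2O[C@H]2COCc2ccccc2)ccc1OCc1ccccc1 | intermediate
6 | 3,4-dihydroxybenzaldehyde | O=Cc1ccc(O)c(O)c1 | starting material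
7 | 4-{[(1R,2S)-3-(benzyloxy)-1-[4-(benzyloxy)-3-methoxyphenyl]-2-hydroxypropyl]oxy}-3-hydroxybenzaldehyde | COc1cc([C@@H](Oc2ccc(C=O)cc2O)[C@@H](O)COCc2ccccc2)ccc1OCc1ccccc1 | intermediate
8 | (2R,3R)-2-[4-(benzyloxy)-3-methoxyphenyl]-3-[(benzyloxy)methyl]-2,3-dihydro-1,4-benzodioxine-6-carbaldehyde | COc1cc([C@H]2Oc3ccc(C=O)cc3O[C@@H]2COCc2ccccc2)ccc1OCc1ccccc1 | intermediate
9 | methyl 2-(benzyloxy)acetate | COC(=O)COCc1ccccc1 | starting material
10 | lithium 2-(benzyloxy)-1-methoxyethen-1-olate (lithium enolate of 9, formed in the flask) | [Li+].COC([O-])=COCc1ccccc1 | intermediate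
11 | methyl 2-(benzyloxy)-3-hydroxy-3-Bdx-propanoate (mixture of diastereomers at C2 and C3 of the propanoate) | COc1cc([C@H]2Oc3ccc(C(O)C(OCc4ccccc4)C(=O)OC)cc3O[C@@H]2COCc2ccccc2)ccc1OCc1ccccc1 | intermediate
12 | methyl 2-(benzyloxy)-3-[(methanesulfonyl)oxy]-3-Bdx-propanoate (mixture of diastereomers, formed in the flask) | COc1cc([C@H]2Oc3ccc(C(OS(C)(=O)=O)C(OCc4ccccc4)C(=O)OC)cc3O[C@@H]2COCc2ccccc2)ccc1OCc1ccccc1 | intermediate
13 | methyl (2Z)-2-(benzyloxy)-3-Bdx-prop-2-enoate | COc1cc([C@H]2Oc3ccc(/C=C(OCc4ccccc4)/C(=O)OC)cc3O[C@@H]2COCc2ccccc2)ccc1OCc1ccccc1 | intermediate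
14 | (2Z)-2-(benzyloxy)-3-Bdx-N-methoxy-N-methylprop-2-enamide | COc1cc([C@H]2Oc3ccc(/C=C(OCc4ccccc4)/C(=O)N(C)OC)cc3O[C@@H]2COCc2ccccc2)ccc1OCc1ccccc1 | intermediate
15 | methyl 3,5-dioxohexanoate | COC(=O)CC(=O)CC(C)=O | starting material
16 | trilithium trianion of methyl 3,5-dioxohexanoate (formed in the flask) | [Li+].[Li+].[Li+].C=C([O-])C=C([O-])C=C([O-])OC | intermediate
17 | methyl (8Z)-8-(benzyloxy)-9-Bdx-3,5,7-trioxonon-8-enoate | COc1cc([C@H]2Oc3ccc(/C=C(OCc4ccccc4)/C(=O)CC(=O)CC(=O)CC(=O)OC)cc3O[C@@H]2COCc2ccccc2)ccc1OCc1ccccc1 | intermediate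
18 | (2Z)-2-(benzyloxy)-3-Bdx-1-(2,4,6-trihydroxyphenyl)prop-2-en-1-one | COc1cc([C@H]2Oc3ccc(/C=C(OCc4ccccc4)/C(=O)c4c(O)cc(O)cc4O)cc3O[C@@H]2COCc2ccccc2)ccc1OCc1ccccc1 | intermediate
19 | 3-(benzyloxy)-2-Bdx-5,7-dihydroxy-2,3-dihydro-4H-chromen-4-one (mixture at C2 and C3 of the chromanone, formed in the flask) | COc1cc([C@H]2Oc3ccc(C4Oc5cc(O)cc(O)c5C(=O)C4OCc4ccccc4)cc3O[C@@H]2COCc2ccccc2)ccc1OCc1ccccc1 | intermediate
20 | 3-(benzyloxy)-2-Bdx-5,7-dihydroxy-4H-chromen-4-one | COc1cc([C@H]2Oc3ccc(-c4oc5cc(O)cc(O)c5c(=O)c4OCc4ccccc4)cc3O[C@@H]2COCc2ccccc2)ccc1OCc1ccccc1 | intermediate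
21 | 3,5,7-trihydroxy-2-[(2R,3R)-2-(4-hydroxy-3-methoxyphenyl)-3-(hydroxymethyl)-2,3-dihydro-1,4-benzodioxin-6-yl]-4H-chromen-4-one | COc1cc([C@H]2Oc3ccc(-c4oc5cc(O)cc(O)c5c(=O)c4O)cc3O[C@@H]2CO)ccc1O | target

Total step count: 13.
Longest linear sequence: 13 steps (1 to 21); 6, 9 and 15 are purchased and enter directly.

Steps most likely to fail

1. Step 11 (key step). The chain may close by aldol addition of the C2 methylene to the C7 ketone, fragment by retro-Claisen cleavage, or take up methoxide at the enone instead of folding into ring A. The fallback sets out from Weinreb amide 14 and buys ring A instead of building it. Phloroglucinol is converted (MOMCl, i-Pr2NEt, CH2Cl2) into 1,3,5-tris(methoxymethoxy)benzene F1. n-BuLi (THF, 0 °C) lithiates it between two acetal oxygens to give 2-lithio-1,3,5-tris(methoxymethoxy)benzene F2. This aryllithium is acylated by 14 at −78 °C to give the tris(methoxymethyl)-protected chalcone F3. HCl in MeOH (40 °C) removes the three acetals, and the route is rejoined at chalcone 18.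

2. Step 10. Proton transfer or conjugate addition may compete with acylation, and the free triketo ester may condense with itself during isolation. The fallback sets out from 14 and uses a lactone-masked chain. Purchased 4-hydroxy-6-methyl-2H-pyran-2-one is deprotonated twice (LiN(i-Pr)2, 2.2 equiv, THF, −78 °C) to give the dilithium dianion of 4-hydroxy-6-methyl-2H-pyran-2-one F4. Its methyl-derived carbanion is acylated by 14 to give the 6-(acylmethyl)-4-hydroxy-2-pyranone F5, a storable lactone form of the triketo acid. Mg(OMe)2 in MeOH opens the lactone by methanolysis to triketo ester 17 in the flask, where the route is rejoined and step 11 follows without isolation.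

3. Step 3. The titanium alkoxide may assist opening of the electron-rich benzylic epoxide during reaction or work-up, with loss of material and of enantiopurity. The fallback sets out from allylic alcohol 3 and uses a metal-free epoxidation under basic buffer. Benzylation first (NaH, BnBr, THF) gives the cinnamyl benzyl ether F6. Shi epoxidation with the L-fructose-derived ketone (the enantiomer of the common D-fructose-derived catalyst), KHSO5 and K2CO3 buffer (MeCN–dimethoxymethane–H2O, 0 °C) should then give epoxide 5 directly, where the route is rejoined.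

Further compounds
F1 | step 11 | 1,3,5-tris(methoxymethoxy)benzene | COCOc1cc(OCOC)cc(OCOC)c1
F2 | step 11 | 2-lithio-1,3,5-tris(methoxymethoxy)benzene | [Li]c1c(OCOC)cc(OCOC)cc1OCOC
F3 | step 11 | (2Z)-2-(benzyloxy)-3-Bdx-1-[2,4,6-tris(methoxymethoxy)phenyl]prop-2-en-1-one | COc1cc([C@H]2Oc3ccc(/C=C(OCc4ccccc4)/C(=O)c4c(OCOC)cc(OCOC)cc4OCOC)cc3O[C@@H]2COCc2ccccc2)ccc1OCc1ccccc1
F4 | step 10 | dilithium dianion of 4-hydroxy-6-methyl-2H-pyran-2-one | [Li+].[Li+].[CH2-]C1=CC([O-])=CC(=O)O1
F5 | step 10 | 6-[(3Z)-3-(benzyloxy)-4-Bdx-2-oxobut-3-en-1-yl]-4-hydroxy-2H-pyran-2-one | COc1cc([C@H]2Oc3ccc(/C=C(OCc4ccccc4)/C(=O)CC4=CC(O)=CC(=O)O4)cc3O[C@@H]2COCc2ccccc2)ccc1OCc1ccccc1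
F6 | step 3 | 1-(benzyloxy)-4-[(1E)-3-(benzyloxy)prop-1-en-1-yl]-2-methoxybenzene | COc1cc(/C=C/COCc2ccccc2)ccc1OCc1ccccc1
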